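**The vessel.** This closed, stirred, isothermal vessel holds one flask, and I have one followed run of that same flask, so neither second substrate nor free catalyst has been varied.

| flask | starting material | second substrate | free catalyst | added ligand | remark |
|---|---|---|---|---|---|
| spring | 0.40 M | 0.40 M | 0.80 mM | 0.60 mM | the very flask that is asked about, followed so far |
| flask | 0.40 M | 0.400 M | 0.80 mM | 0.60 mM |  |

- spring (time / min: target / %, starting material / %): 0.250: 0, 100.1; 0.667: 1.7, 98.6; 1.33: 2.3, 98.2; 2.00: 4.1, 96.7; 3.00: 5.4, 94.3; 4.00: 8.2, 92.4; 5.00: 8.6, 90.6

(each reading ± 0.5 percentage points)

- what was read earlier has a scatter of 0.5 percentage points, one standard deviation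
- no earlier run changes the charge of free catalyst; that part of a forecast is a guess
- no earlier run changes the charge of second substrate; that part of a forecast is a guess

1. factor on the rate of making target when 10% of the starting material are converted if second substrate is charged twice over
2. factor on the rate when 10% of the starting material are converted if free catalyst is charged at 0.15 mM instead

**Main step.** I begin with the conversion of starting material into target on the catalyst and nothing else. The last reading, 8.6% of target after 5.00 min, gives 8.60 min⁻¹, and this is the turnover frequency, the target made per minute per catalyst charged. It carries the scatter of 0.5 percentage points. If it holds at another charge, the rate is this number times the catalyst: 6.88 mM min⁻¹ now and 1.29 mM min⁻¹ at 0.15 mM, a factor of 0.187.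

**Second substrate.** Now I add second substrate. If it meets the same catalyst, it shifts the turnover frequency, but this run cannot show the direction. My own guess for dbl is 1.

**Added ligand.** Last comes the ligand, at 0.60 mM. If it binds tightly, 0.200 mM of catalyst works now, while the smaller charge stands below the ligand and the rate there nearly dies. If it binds weakly, it takes a similar share at both charges and the factor stays 0.187. The readings cannot separate these two, and I commit to 0.187, with tight binding as the risk.

**The forecast.** The forecast gives 1.5 for dbl and 0.1 for the ratio, reasoning: “If ligand binds tightly and poisons it, only 0.20 mM is free now”. We differ on both, 1 against 1.5 and 0.187 against 0.1.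

**The result.** The simulation gives 0.775 for dbl and 0.187 for the ratio, from this scheme:

    starting material + free catalyst ⇌ catalyst intermediate A (K = 83.0 M⁻¹, k = 2.86 M⁻¹ s⁻¹)
    catalyst intermediate A → free catalyst + target (k = 0.310 s⁻¹)
    second substrate + free catalyst ⇌ catalyst intermediate B (K = 25.8 M⁻¹, k = 2.19 M⁻¹ s⁻¹)
    catalyst intermediate B → free catalyst + second product (k = 0.380 s⁻¹)
    free catalyst + added ligand ⇌ idle complex (K = 560 M⁻¹, k = 42.2 M⁻¹ s⁻¹)

**What stands.** Per catalyst charged, the flask at 0.15 mM turns over at 1.000 times the rate of the flask at 0.80 mM, and the flask with doubled second substrate at 0.775 times that rate, which on my scattered reading of 8.60 min⁻¹ is an estimate of 6.67 min⁻¹. In the flask at 0.80 mM, the ligand exchange relaxes with a half-life of 0.110 min, far shorter than the 5.31 min taken to reach 10% conversion. At that conversion the idle complex holds 5.15% of the catalyst there, and catalyst intermediate B holds 28.8% in the flask at 0.15 mM.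

All runs come from a simulation for substances that don't exist; the scatter is artificial.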